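**Strategy.** The flavanone is cut across ring C at O1–C2 and C3–C4. The O1–C8a–C4a–C4 unit of ring A, raised to a 4-methoxy ortho-quinone methide by a chiral phosphoric acid acting on a salicylaldehyde dimethyl acetal, serves as heterodiene; the C2=C3 alkene of a ring B styrene, polarised by its para oxygen, is the dienophile. One cycloaddition closes the pyran, forms both bonds and sets C2 (S), leaving C4 at the alcohol oxidation level as a methyl ether. The precursor is 5-geranyl-2-hydroxy-4,6-bis(MOM)benzaldehyde dimethyl acetal, whose single free phenol lies para to geranyl; this acid-labile phenolic acetal is unmasked by fluoride only in the preceding step.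

Key step: step 8

Abbreviations: MOM = methoxymethyl; TIPS = triisopropylsilyl; geranyl = (2E)-3,7-dimethylocta-2,6-dien-1-yl.

Assumption: the sense of induction of the chiral acid in step 8 cannot be predicted with confidence. The route is written for the enantiomer of the acid that a pilot run shows to be the one giving the (2S) adduct.

Design remark: ring A is built from 2,4,6-trihydroxybenzaldehyde, so the formyl carbon is present from the start. The geranyl group is placed by directed metalation between the two MOM ethers, and the free phenol next to the acetal is released under basic conditions.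

**Step 1**
Reactants: 1 2,4,6-trihydroxybenzaldehyde
Product: 2 2-hydroxy-4,6-bis(methoxymethoxy)benzaldehyde
Conditions: MOMCl (2.2 equiv), i-Pr2NEt, CH2Cl2, 0 °C → rt
Reagents that add atoms: chloromethyl methyl ether, COCCl
Why: Base-mediated O-alkylation (MOM protection) should cap the 4-OH and one ortho OH, while the remaining ortho OH is deactivated by its hydrogen bond to the formyl group and stays free with about two equivalents of MOMCl.

**Step 2**
Reactants: 2 2-hydroxy-4,6-bis(methoxymethoxy)benzaldehyde
Product: 3 2,4-bis(methoxymethoxy)-6-(triisopropylsilyloxy)benzaldehyde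
Conditions: TIPSCl, imidazole, 4-(dimethylamino)pyridine (cat.), DMF, rt → 40 °C
Reagents that add atoms: triisopropylsilyl chloride, CC(C)[Si](Cl)(C(C)C)C(C)C
Why: Imidazole-promoted O-silylation of the last phenol gives a bulky aryl silyl ether that tolerates n-BuLi, directs lithiation poorly and is later removed by fluoride without acid.

**Step 3**
Reactants: 3 2,4-bis(methoxymethoxy)-6-(triisopropylsilyloxy)benzaldehyde
Product: 4 2,4-bis(methoxymethoxy)-6-(triisopropylsilyloxy)benzaldehyde dimethyl acetal
Conditions: HC(OMe)3, MeOH, pyridinium p-toluenesulfonate (2 mol %), rt; then Et3N, basic work-up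
Reagents that add atoms: trimethyl orthoformate, COC(OC)OC; methanol, CO
Why: Acid-catalysed acetalisation with the orthoformate as water scavenger should proceed readily because the electron-rich aldehyde ionises easily to its oxocarbenium ion, and the weak acid at room temperature spares the MOM and aryl silyl ethers.

**Step 4**
Reactants: 4 2,4-bis(methoxymethoxy)-6-(triisopropylsilyloxy)benzaldehyde dimethyl acetal; 5 geranyl bromide
Product: 7 3-geranyl-2,4-bis(methoxymethoxy)-6-(triisopropylsilyloxy)benzaldehyde dimethyl acetal, via aryllithium 6 (not isolated)
Conditions: n-BuLi, TMEDA, THF, −20 → 0 °C; then CuBr·SMe2 (10 mol %), 5, −78 °C → rt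
Reagents that add atoms: none
Why: Directed ortho-metalation followed by copper-catalysed SN2 allylation: the only C–H flanked by two chelating MOM ethers is lithiated in preference to the C–H next to the bulky, non-coordinating silyl ether, and the primary allylic bromide is displaced at its CH2 terminus with retention of the E alkene.

**Step 5**
Reactants: 7 3-geranyl-2,4-bis(methoxymethoxy)-6-(triisopropylsilyloxy)benzaldehyde dimethyl acetal
Product: 8 5-geranyl-2-hydroxy-4,6-bis(methoxymethoxy)benzaldehyde dimethyl acetal
Conditions: Bu4NF, THF, 0 °C; pH 7 buffer work-up, filtration through Et3N-deactivated silica, used at once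
Reagents that add atoms: none
Why: Fluoride-induced cleavage of the aryl silyl ether (desilylation) releases the phenol under basic conditions, so the acid-sensitive phenolic acetal and the MOM ethers never meet acid before the key step.

**Step 6**
Reactants: 9 3,4-dihydroxy-5-methoxybenzaldehyde
Product: 10 3-methoxy-4,5-bis(methoxymethoxy)benzaldehyde
Conditions: MOMCl (2.5 equiv), i-Pr2NEt, CH2Cl2, 0 °C → rt
Reagents that add atoms: chloromethyl methyl ether, COCCl
Why: Base-mediated O-alkylation (MOM protection) of both catechol hydroxyls removes the acidic protons before the Wittig step and puts the same protecting group on ring B as on ring A, so one final deprotection suffices.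

**Step 7**
Reactants: 10 3-methoxy-4,5-bis(methoxymethoxy)benzaldehyde
Product: 11 3-methoxy-4,5-bis(methoxymethoxy)styrene
Conditions: Ph3PCH3Br, KOt-Bu, THF, 0 °C → rt
Reagents that add atoms: methyltriphenylphosphonium bromide, C[P+](c1ccccc1)(c1ccccc1)c1ccccc1.[Br-]
Why: Wittig methylenation of the aryl aldehyde with the non-stabilised ylide should be clean, since the MOM and methyl ethers are inert to the basic conditions.

**Step 8**
Reactants: 8 5-geranyl-2-hydroxy-4,6-bis(methoxymethoxy)benzaldehyde dimethyl acetal; 11 3-methoxy-4,5-bis(methoxymethoxy)styrene
Product: 13 (2S,4S)-6-geranyl-4-methoxy-2-[3-methoxy-4,5-bis(methoxymethoxy)phenyl]-5,7-bis(methoxymethoxy)chroman, via methoxy ortho-quinone methide 12 (not isolated)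
Conditions: 3,3'-bis(2,4,6-triisopropylphenyl)-1,1'-binaphthyl-2,2'-diyl hydrogen phosphate (10 mol %, enantiomer chosen for the (2S) adduct), 11 (2.5 equiv), 5 Å molecular sieves, toluene, −20 → 0 °C; Et3N quench
Reagents that add atoms: none
Why: Proposed new method: the phosphoric acid protonates one acetal oxygen of 8 and, assisted by the ortho phenol, methanol is lost (and taken up by the sieves) to give the 4-methoxy ortho-quinone methide 12, which in its O-protonated form is a phenol-stabilised oxocarbenium ion held in a hydrogen-bonded ion pair with the chiral phosphate. The CH2 terminus of styrene 11 attacks the carbenium carbon (future C4) while the phenolic oxygen closes on the developing benzylic cation (future C2) in a concerted but asynchronous inverse-electron-demand oxa-[4+2] cycloaddition, so the six-membered pyran ring C is closed by forming C3–C4 and O1–C2 in one event from the O1–C8a–C4a–C4 heterodiene and the C2=C3 dienophile. The closest known reactions are the achiral-acid-catalysed [4+2] of salicylaldehyde acetals with styrenes to 4-alkoxy-2-arylchromans and the chiral phosphoric acid-catalysed enantioselective cycloadditions of ortho-quinone methides with electron-rich alkenes; what is new is the enantioselective intermolecular use of an acetal-derived alkoxy quinone methide with a simple styrene. C2 is set by the catalyst, whose 3,3'-aryl groups should shield one face of the bound heterodiene so that the styrene approaches from the open face, and C4 follows from the endo orientation of the aryl group (2,4-cis) but is of no consequence because either C4 epimer converges in step 9. The step needs O1-to-benzylic regiochemistry, secured by the aryl- and para-oxygen-stabilised cation character at the styrene benzylic carbon; it needs a single heterodiene oxygen, secured because the only free phenol of 8 is the one para to the geranyl group, which fixes geranyl at C6; and it needs preference for the styrene over the geranyl alkenes, secured by the conjugated styrene used in excess and by the meta placement of the geranyl chain, which rules out intramolecular capture.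

**Step 9**
Reactants: 13 (2S,4S)-6-geranyl-4-methoxy-2-[3-methoxy-4,5-bis(methoxymethoxy)phenyl]-5,7-bis(methoxymethoxy)chroman
Product: 14 (2S)-6-geranyl-2-[3-methoxy-4,5-bis(methoxymethoxy)phenyl]-5,7-bis(methoxymethoxy)chroman-4-ol (mixture of C4 epimers)
Conditions: pyridinium p-toluenesulfonate (0.2 equiv), acetone/H2O (4:1), 40 °C; NaHCO3 quench
Reagents that add atoms: water, O
Why: Acid-catalysed SN1 solvolysis of the benzylic ether should be easy because the C4 cation is stabilised by O1 and the C5 and C7 oxygens and is captured by water in large excess, while the aryl MOM ethers survive the weak acid; C4 becomes an epimer mixture and C2 is not touched.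

**Step 10**
Reactants: 14 (2S)-6-geranyl-2-[3-methoxy-4,5-bis(methoxymethoxy)phenyl]-5,7-bis(methoxymethoxy)chroman-4-ol
Product: 15 (2S)-6-geranyl-2-[3-methoxy-4,5-bis(methoxymethoxy)phenyl]-5,7-bis(methoxymethoxy)chroman-4-one
Conditions: Dess–Martin periodinane, NaHCO3, CH2Cl2, 0 °C → rt
Reagents that add atoms: none
Why: Dess–Martin oxidation of the secondary benzylic alcohol converts both C4 epimers into the one ketone; the buffered, non-basic medium avoids retro-oxa-Michael ring opening, so C2 keeps its S configuration, and the alkenes are not attacked.

**Step 11**
Reactants: 15 (2S)-6-geranyl-2-[3-methoxy-4,5-bis(methoxymethoxy)phenyl]-5,7-bis(methoxymethoxy)chroman-4-one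
Product: 16 (2S)-6-geranyl-5,7-dihydroxy-2-(3,4-dihydroxy-5-methoxyphenyl)chroman-4-one (CNP0110161.1)
Conditions: 3 M aq. HCl/MeOH (1:4), 40 °C, stopped at full conversion
Reagents that add atoms: none
Why: Acid-catalysed acetal exchange with methanol removes the four MOM groups as dimethoxymethane; the moderate temperature and short reaction time are chosen to limit protonation of the geranyl alkenes and any acid-promoted ring opening at C2.

**Compound list**

1 | 2,4,6-trihydroxybenzaldehyde | O=Cc1c(O)cc(O)cc1O | starting material
2 | 2-hydroxy-4,6-bis(methoxymethoxy)benzaldehyde | O=Cc1c(O)cc(OCOC)cc1OCOC | intermediate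
3 | 2,4-bis(methoxymethoxy)-6-(triisopropylsilyloxy)benzaldehyde | O=Cc1c(O[Si](C(C)C)(C(C)C)C(C)C)cc(OCOC)cc1OCOC | intermediate
4 | 2,4-bis(methoxymethoxy)-6-(triisopropylsilyloxy)benzaldehyde dimethyl acetal | COC(OC)c1c(O[Si](C(C)C)(C(C)C)C(C)C)cc(OCOC)cc1OCOC | intermediate
5 | geranyl bromide, (2E)-1-bromo-3,7-dimethylocta-2,6-diene | CC(C)=CCC/C(C)=C/CBr | starting material
6 | aryllithium: 4 lithiated at the ring carbon between the two MOM ethers | COC(OC)c1c(O[Si](C(C)C)(C(C)C)C(C)C)cc(OCOC)c([Li])c1OCOC | intermediate (not isolated)
7 | 3-geranyl-2,4-bis(methoxymethoxy)-6-(triisopropylsilyloxy)benzaldehyde dimethyl acetal | COC(OC)c1c(O[Si](C(C)C)(C(C)C)C(C)C)cc(OCOC)c(C/C=C(\C)CCC=C(C)C)c1OCOC | intermediate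
8 | 5-geranyl-2-hydroxy-4,6-bis(methoxymethoxy)benzaldehyde dimethyl acetal | COC(OC)c1c(O)cc(OCOC)c(C/C=C(\C)CCC=C(C)C)c1OCOC | intermediate
9 | 3,4-dihydroxy-5-methoxybenzaldehyde | COc1cc(C=O)cc(O)c1O | starting material
10 | 3-methoxy-4,5-bis(methoxymethoxy)benzaldehyde | COc1cc(C=O)cc(OCOC)c1OCOC | intermediate
11 | 3-methoxy-4,5-bis(methoxymethoxy)styrene | COc1cc(C=C)cc(OCOC)c1OCOC | intermediate
12 | 4-geranyl-6-(methoxymethylene)-3,5-bis(methoxymethoxy)cyclohexa-2,4-dien-1-one (methoxy ortho-quinone methide, exocyclic geometry not defined) | COC=C1C(=O)C=C(OCOC)C(C/C=C(\C)CCC=C(C)C)=C1OCOC | intermediate (not isolated)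
13 | (2S,4S)-6-geranyl-4-methoxy-2-[3-methoxy-4,5-bis(methoxymethoxy)phenyl]-5,7-bis(methoxymethoxy)chroman (2,4-cis) | COc1cc([C@@H]2C[C@H](OC)c3c(cc(OCOC)c(C/C=C(\C)CCC=C(C)C)c3OCOC)O2)cc(OCOC)c1OCOC | intermediate
14 | (2S)-6-geranyl-2-[3-methoxy-4,5-bis(methoxymethoxy)phenyl]-5,7-bis(methoxymethoxy)chroman-4-ol, C4 epimer mixture | COc1cc([C@@H]2CC(O)c3c(cc(OCOC)c(C/C=C(\C)CCC=C(C)C)c3OCOC)O2)cc(OCOC)c1OCOC | intermediate
15 | (2S)-6-geranyl-2-[3-methoxy-4,5-bis(methoxymethoxy)phenyl]-5,7-bis(methoxymethoxy)chroman-4-one | COc1cc([C@@H]2CC(=O)c3c(cc(OCOC)c(C/C=C(\C)CCC=C(C)C)c3OCOC)O2)cc(OCOC)c1OCOC | intermediate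
16 | (2S)-6-geranyl-5,7-dihydroxy-2-(3,4-dihydroxy-5-methoxyphenyl)chroman-4-one | COc1cc([C@@H]2CC(=O)c3c(cc(O)c(C/C=C(\C)CCC=C(C)C)c3O)O2)cc(O)c1O | target

**Step count and risk**

Total: 11 steps. Longest linear sequence: 9 steps (steps 1–5, then 8–11); the styrene branch (steps 6–7) joins at step 8.

Steps most likely to fail:

1. Step 8 (proposed new method). The chiral ion pair may discriminate the two faces of the heterodiene poorly. The cycloaddition may also be slow: the oxocarbenium ion carries two further alkoxy donors, and the styrene's para oxygen, flanked by two ortho substituents, donates less than in a simple 4-alkoxystyrene. The cation could then be captured by the geranyl alkenes or by the free ring carbon of a second molecule of 8, and the product could re-ionise at C4. Fallback with known chemistry: starting from 8 and 11, the cycloaddition is run with an achiral acid, diphenyl hydrogen phosphate (10 mol %) in CH2Cl2 at −40 °C, which is the established acid-catalysed [4+2] of salicylaldehyde acetals with styrenes. This should give the racemic 2,4-cis adduct, that is 13 together with its mirror image (2R,4R)-6-geranyl-4-methoxy-2-[3-methoxy-4,5-bis(methoxymethoxy)phenyl]-5,7-bis(methoxymethoxy)chroman F1. The enantiomers are separated by preparative HPLC on an amylose tris(3,5-dimethylphenylcarbamate) phase, and the route is rejoined at 13. Asymmetric induction is thereby replaced by racemic synthesis plus resolution.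

2. Step 9. The C4 cation may lose a proton to give the flav-3-ene, may be captured by C8 of a second molecule (Friedel–Crafts oligomerisation), or the acid may start to remove MOM groups. Fallback: starting from 13, 2,3-dichloro-5,6-dicyano-1,4-benzoquinone (1.1 equiv) in CH2Cl2/pH 7 buffer at 0 °C abstracts the C4 hydride, a known oxidation of electron-rich benzylic methyl ethers to carbonyl compounds. Water adds to the resulting methoxy-stabilised oxocarbenium ion and the hemiketal loses methanol, giving ketone 15 directly. The route is rejoined at 15 and steps 9 and 10 are bypassed; no compound outside the list is made (F0). The oxidant would be kept near one equivalent and cold so that the benzylic, allylic CH2 of the geranyl group is not attacked.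

3. Step 5. The phenolic acetal may lose methanol, hydrolyse or oligomerise during work-up and storage. Fallback: starting from 7, the order of unmasking is changed. Bu4NF followed by stirring with dilute aqueous acetic acid desilylates and hydrolyses the acetal, giving the stable, hydrogen-bonded salicylaldehyde 5-geranyl-2-hydroxy-4,6-bis(methoxymethoxy)benzaldehyde F2, which can be purified and stored. Immediately before the cycloaddition, F2 is converted into 8 in the reaction vessel with trimethyl orthoformate and the acid catalyst in toluene (the known in situ acetalisation of salicylaldehydes used in three-component cycloadditions). Volatiles are removed and 8 is carried into step 8 without isolation, so the route is rejoined at 8.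

**Further compounds**

F1 | step 8 | (2R,4R)-6-geranyl-4-methoxy-2-[3-methoxy-4,5-bis(methoxymethoxy)phenyl]-5,7-bis(methoxymethoxy)chroman | COc1cc([C@H]2C[C@@H](OC)c3c(cc(OCOC)c(C/C=C(\C)CCC=C(C)C)c3OCOC)O2)cc(OCOC)c1OCOC
F0 | step 9 | none | none
F2 | step 5 | 5-geranyl-2-hydroxy-4,6-bis(methoxymethoxy)benzaldehyde | O=Cc1c(O)cc(OCOC)c(C/C=C(\C)CCC=C(C)C)c1OCOC
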